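Cuts, in retrosynthetic order: the two O–Si bonds; C2–C1' (ring B off ring C, back to a flat 8-geranylchromone); C1''–C2'' together with C3''–CH3 of the geranyl chain (back to an 8-(bromomethyl)chromone, 6-methylhept-5-en-1-yne and AlMe3); the C–Br bond at the C8 methyl carbon; O1–C2 and C2–C3 of ring C (back to 2,4-dihydroxy-3-methylacetophenone and a one-carbon amide acetal).
Enabling feature: C1'' is a benzylic CH2 on C8 of ring A, held between O7 and O1. Its partner C2'' is the sp2 CH of an E-trisubstituted alkene whose other end, C3'', bears CH3. A benzylic halide and the alkenylalane from syn-methylalumination of a terminal alkyne deliver exactly this benzyl–alkenyl bond, so three components give chain, methyl branch, E geometry and C8 attachment in one flask.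
Forward order: ring A is bought with the C8 carbon in place. Ring C is closed first, at the chromone oxidation level; this is a helper, since it has no stereocentre and no C2–H or C3–H2 to be brominated or enolised. CH3 then becomes CH2Br, the chain is joined, ring B is added last and the silyl groups leave at the end.
Stereochemistry: C2''=C3'' (E) comes from syn carbometalation and stereoretentive coupling. C2 (S) comes from a ligand-controlled rhodium-catalysed 1,4-addition of an arylboronic acid to the chromone. This step is placed after all radical, Lewis-acidic and basic operations because 4'-hydroxyflavanones racemise by ring opening.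

Key step: step 5

Remark on numbering: flavanone numbering is used (O1, C2 to C8a, ring B primed, geranyl carbons double-primed; geranyl = (2E)-3,7-dimethylocta-2,6-dien-1-yl).
Assumption: the sense of induction in step 6 is taken from the quadrant model of (S)-biaryl bisphosphine rhodium catalysts with cyclic enones, which maps onto 2S here; the antipodal ligand is equally available should the assignment prove reversed.

Step 1
Reactants: 1 1-(2,4-dihydroxy-3-methylphenyl)ethan-1-one
Product: 2 1-[2-hydroxy-3-methyl-4-(triisopropylsilyloxy)phenyl]ethan-1-one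
Conditions: iPr3SiCl (1.1 equiv), imidazole (2.2 equiv), DMF, 0 °C to rt
Reagents that add atoms: triisopropylsilyl chloride, CC(C)[Si](Cl)(C(C)C)C(C)C
Why: Chemoselective O-silylation, in which the C2 hydroxyl is locked in a hydrogen bond to the acetyl carbonyl and flanked on both sides, so the bulky silyl chloride should react only at the free and more acidic C4 hydroxyl.

Step 2
Reactants: 2 1-[2-hydroxy-3-methyl-4-(triisopropylsilyloxy)phenyl]ethan-1-one
Product: 4 8-methyl-7-(triisopropylsilyloxy)-4H-chromen-4-one, via enaminone 3 (not isolated)
Conditions: Me2NCH(OMe)2 (2 equiv), toluene, 100 °C; concentrate; 2 M aq HCl, CH2Cl2, rt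
Reagents that add atoms: N,N-dimethylformamide dimethyl acetal, COC(OC)N(C)C
Why: Enaminone synthesis of chromones, in which the acetyl CH3 condenses with the amide acetal to the (E)-enaminone 3 and, on protonation, the chelated phenol adds to the β-carbon and expels dimethylamine (6-endo addition–elimination), while the hindered and electron-poor aryl triisopropylsilyl ether should withstand brief dilute acid.

Step 3
Reactants: 4 8-methyl-7-(triisopropylsilyloxy)-4H-chromen-4-one
Product: 5 8-(bromomethyl)-7-(triisopropylsilyloxy)-4H-chromen-4-one
Conditions: NBS (1.05 equiv), AIBN (5 mol %), PhCF3, 80 °C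
Reagents that add atoms: N-bromosuccinimide, O=C1CCC(=O)N1Br
Why: Wohl–Ziegler bromination, in which the bromine atom abstracts hydrogen from the only benzylic C–H bonds present (the flat chromone has no flavanone-type C2–H or C3–H2), the radical being stabilised by O7 and O1, while the C4 carbonyl group, the non-polar medium and the bulk of the silyl group next to C6 should hold back ionic bromination of ring A.

Step 4
Reactants: 6 6-methylhept-5-en-2-one
Product: 8 6-methylhept-5-en-1-yne, via enol phosphate 7 (not isolated)
Conditions: LiN(iPr)2 (1.05 equiv), THF, −78 °C; ClP(O)(OEt)2 (1.1 equiv), −78 °C to rt; LiN(iPr)2 (2.3 equiv), −78 °C to rt; H2O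
Reagents that add atoms: none
Why: Conversion of a methyl ketone into a terminal alkyne by enol phosphate elimination, in which kinetic deprotonation at CH3 and O-phosphorylation give the 1-alken-2-yl phosphate 7, from which excess amide base removes a vinylic hydrogen and expels diethyl phosphate, the trisubstituted alkene staying untouched.

Step 5
Reactants: 8 6-methylhept-5-en-1-yne; 5 8-(bromomethyl)-7-(triisopropylsilyloxy)-4H-chromen-4-one
Product: 10 8-[(2E)-3,7-dimethylocta-2,6-dien-1-yl]-7-(triisopropylsilyloxy)-4H-chromen-4-one, via alkenylalane 9 (not isolated)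
Conditions: 8 (1.5 equiv), AlMe3 (3 equiv), Cp2ZrCl2 (0.3 equiv), CH2Cl2, 0 °C to rt; solvent and excess AlMe3 off in vacuo, THF; 5 (1.0 equiv), Pd(PPh3)4 (5 mol %), 0 °C to rt
Reagents that add atoms: trimethylaluminium, C[Al](C)C
Why: Cp2ZrCl2-catalysed syn-methylalumination (Negishi carboalumination) of the terminal alkyne of 8 places CH3 on the internal and AlMe2 on the terminal carbon from the same face, so that alane 9 carries the C3'' methyl branch and the E geometry, the trisubstituted C6''=C7'' alkene being inert. Zerovalent palladium then inserts into the benzylic C–Br bond of 5, the alkenyl group passes from aluminium to palladium with retention, and reductive elimination forms the C1''–C2'' bond. The closest known reaction type is the palladium- or nickel-catalysed coupling of carboalumination-derived alkenylalanes with di-ortho-substituted benzylic halides, the established way to polyprenylated arenes and quinones, which tolerates quinone carbonyl groups. No ring is closed and no stereocentre is formed; the one stereo-element, the C2''=C3'' double bond, is controlled by the syn addition and by stereoretentive transmetalation and reductive elimination. Because the electrophile is benzylic and the nucleophile alkenyl, no allyl-metal species arises, so the SN2' transposition, E/Z leakage, O7-alkylation and C6/C8 mixtures of a direct geranylation cannot occur, the site having been fixed by the C8 carbon bought with 1. The selectivity needed is coupling faster than attack of Al–C bonds on C4=O or C2 of ring C and faster than Lewis-acid ionisation of the bromide; it is secured by stripping excess AlMe3, by THF as donor solvent, by the vinylogous-ester nature and fixed s-trans geometry of the chromone, and by preferential transfer of alkenyl over methyl to palladium.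

Step 6
Reactants: 10 8-[(2E)-3,7-dimethylocta-2,6-dien-1-yl]-7-(triisopropylsilyloxy)-4H-chromen-4-one; 11 4-(tert-butyldimethylsilyloxy)phenylboronic acid
Product: 12 (2S)-2-[4-(tert-butyldimethylsilyloxy)phenyl]-8-[(2E)-3,7-dimethylocta-2,6-dien-1-yl]-7-(triisopropylsilyloxy)chroman-4-one
Conditions: 11 (2.5 equiv), [RhCl(C2H4)2]2 (1.5 mol %), (S)-MeO-F12-BIPHEP (3.3 mol %), KOH (10 mol %), toluene–H2O (10:1), 25 °C
Reagents that add atoms: none
Why: Hayashi–Miyaura asymmetric 1,4-addition, in which the aryl-rhodium species formed by transmetalation from 11 inserts the C2=C3 bond of the chromone on the face left open by the (S)-configured electron-poor biaryl bisphosphine (the quadrant model that gives (S)-3-arylcyclohexanones, which maps onto 2S here), and hydrolysis of the oxa-π-allyl rhodium enolate releases 12 under almost neutral conditions in which the isolated trisubstituted alkenes, both silyl ethers and the new C2 stereocentre should persist.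

Step 7
Reactants: 12 (2S)-2-[4-(tert-butyldimethylsilyloxy)phenyl]-8-[(2E)-3,7-dimethylocta-2,6-dien-1-yl]-7-(triisopropylsilyloxy)chroman-4-one
Product: 13 (2S)-7,4'-dihydroxy-8-geranylflavanone
Conditions: Bu4NF (2.5 equiv), AcOH (3 equiv), THF, 0 °C
Reagents that add atoms: none
Why: Fluoride-mediated cleavage of both aryl silyl ethers, driven by Si–F bond formation, with acetic acid protonating each phenoxide as it forms, so that neither base-induced opening of ring C to the chalcone (racemisation at C2) nor acid-induced cyclisation of O7 onto C3'' of the geranyl chain should set in.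

Compound list
1 | 1-(2,4-dihydroxy-3-methylphenyl)ethan-1-one | CC(=O)c1ccc(O)c(C)c1O | starting material
2 | 1-[2-hydroxy-3-methyl-4-(triisopropylsilyloxy)phenyl]ethan-1-one | CC(=O)c1ccc(O[Si](C(C)C)(C(C)C)C(C)C)c(C)c1O | intermediate
3 | (E)-3-(dimethylamino)-1-[2-hydroxy-3-methyl-4-(triisopropylsilyloxy)phenyl]prop-2-en-1-one | CN(C)/C=C/C(=O)c1ccc(O[Si](C(C)C)(C(C)C)C(C)C)c(C)c1O | intermediate
4 | 8-methyl-7-(triisopropylsilyloxy)-4H-chromen-4-one | Cc1c(O[Si](C(C)C)(C(C)C)C(C)C)ccc2c1occc2=O | intermediate
5 | 8-(bromomethyl)-7-(triisopropylsilyloxy)-4H-chromen-4-one | BrCc1c(O[Si](C(C)C)(C(C)C)C(C)C)ccc2c1occc2=O | intermediate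
6 | 6-methylhept-5-en-2-one | CC(=O)CCC=C(C)C | starting material
7 | diethyl 6-methylhepta-1,5-dien-2-yl phosphate | C=C(CCC=C(C)C)OP(=O)(OCC)OCC | intermediate
8 | 6-methylhept-5-en-1-yne | C#CCCC=C(C)C | intermediate
9 | [(1E)-2,6-dimethylhepta-1,5-dien-1-yl]dimethylalane | CC(C)=CCC/C(C)=C/[Al](C)C | intermediate
10 | 8-[(2E)-3,7-dimethylocta-2,6-dien-1-yl]-7-(triisopropylsilyloxy)-4H-chromen-4-one | CC(C)=CCC/C(C)=C/Cc1c(O[Si](C(C)C)(C(C)C)C(C)C)ccc2c1occc2=O | intermediate
11 | 4-(tert-butyldimethylsilyloxy)phenylboronic acid | CC(C)(C)[Si](C)(C)Oc1ccc(B(O)O)cc1 | starting material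
12 | (2S)-2-[4-(tert-butyldimethylsilyloxy)phenyl]-8-[(2E)-3,7-dimethylocta-2,6-dien-1-yl]-7-(triisopropylsilyloxy)chroman-4-one | CC(C)=CCC/C(C)=C/Cc1c(O[Si](C(C)C)(C(C)C)C(C)C)ccc2c1O[C@H](c1ccc(O[Si](C)(C)C(C)(C)C)cc1)CC2=O | intermediate
13 | (2S)-7,4'-dihydroxy-8-geranylflavanone | CC(C)=CCC/C(C)=C/Cc1c(O)ccc2c1O[C@H](c1ccc(O)cc1)CC2=O | target

Total step count: 7. Longest linear sequence: 6 (steps 1, 2, 3, 5, 6, 7).

Steps most likely to fail

Step 5. The aluminium species may consume the partners before palladium does. Possible processes are methyl or alkenyl transfer to C4=O, Lewis-acid ionisation of the doubly oxygen-flanked benzylic bromide followed by oligomerisation, and reductive homocoupling of the bromide.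
The fallback gives up the one-flask union and the Lewis-acidic nucleophile in favour of an isolated, neutral organotin partner. It sets out from alane 9 and comes back to the route at 10.
- Alane 9 is quenched with I2 (THF, −30 °C) to give (E)-1-iodo-2,6-dimethylhepta-1,5-diene F1.
- Halogen–lithium exchange (t-BuLi, 2 equiv, Et2O, −78 °C) gives [(1E)-2,6-dimethylhepta-1,5-dien-1-yl]lithium F2.
- F2 is trapped with Bu3SnCl as tributyl[(1E)-2,6-dimethylhepta-1,5-dien-1-yl]stannane F3.
- A Stille coupling of F3 with bromide 5 (Pd2(dba)3, AsPh3, THF, 50 °C, no base, no Lewis acid) should give 10 with retention of the E geometry.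

Step 3. Ionic bromination of ring A at C6 (ortho to the silyloxy group, para to O1) or at C3 may outrun hydrogen abstraction from the C8 methyl group, and HBr formed on the way may strip the silyl group.
The fallback changes the electronic design of the substrate, so that O7 is an acceptor-bound ester during halogenation and coupling and the silyl group is put on only afterwards. It sets out from 4 and comes back at 10.
- Bu4NF/AcOH frees 7-hydroxy-8-methyl-4H-chromen-4-one F4.
- Ac2O in pyridine gives 8-methyl-4-oxo-4H-chromen-7-yl acetate F5, whose ring is too electron-poor for nuclear bromination.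
- NBS/AIBN gives 8-(bromomethyl)-4-oxo-4H-chromen-7-yl acetate F6.
- Coupling with alane 9 under the conditions of step 5 gives 8-geranyl-4-oxo-4H-chromen-7-yl acetate F7.
- Brief methanolysis (catalytic K2CO3, MeOH, 0 °C) gives 8-geranyl-7-hydroxy-4H-chromen-4-one F8.
- iPr3SiCl/imidazole turns F8 into 10.

Step 6. The electron-rich, 8-substituted chromone may insert sluggishly. Facial discrimination may be poor, or partial ring opening of the rhodium enolate may erode the configuration at C2.
The fallback replaces asymmetric C–C bond formation by a kinetic resolution. It sets out from 10 and comes back at 12.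
- The highly active ligand-free catalyst [Rh(OH)(cod)]2 with 11 (dioxane–H2O, 40 °C) should give the racemic flavanone rac-2-[4-(tert-butyldimethylsilyloxy)phenyl]-8-geranyl-7-(triisopropylsilyloxy)chroman-4-one F9.
- Noyori–Ikariya asymmetric transfer hydrogenation with RuCl[(R,R)-TsDPEN](p-cymene) in HCO2H–Et3N, run to about half conversion, should reduce the matched (2R)-ketone to (2R,4R)-2-[4-(tert-butyldimethylsilyloxy)phenyl]-8-geranyl-7-(triisopropylsilyloxy)chroman-4-ol F10, the 2,4-cis alcohol.
- The slower (2S)-ketone remains and is separated by chromatography as 12.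

Further compounds
F1 | step 5 | (E)-1-iodo-2,6-dimethylhepta-1,5-diene | CC(C)=CCC/C(C)=C/I
F2 | step 5 | [(1E)-2,6-dimethylhepta-1,5-dien-1-yl]lithium | CC(C)=CCC/C(C)=C/[Li]
F3 | step 5 | tributyl[(1E)-2,6-dimethylhepta-1,5-dien-1-yl]stannane | CC(C)=CCC/C(C)=C/[Sn](CCCC)(CCCC)CCCC
F4 | step 3 | 7-hydroxy-8-methyl-4H-chromen-4-one | Cc1c(O)ccc2c1occc2=O
F5 | step 3 | 8-methyl-4-oxo-4H-chromen-7-yl acetate | Cc1c(OC(C)=O)ccc2c1occc2=O
F6 | step 3 | 8-(bromomethyl)-4-oxo-4H-chromen-7-yl acetate | BrCc1c(OC(C)=O)ccc2c1occc2=O
F7 | step 3 | 8-geranyl-4-oxo-4H-chromen-7-yl acetate | CC(C)=CCC/C(C)=C/Cc1c(OC(C)=O)ccc2c1occc2=O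
F8 | step 3 | 8-geranyl-7-hydroxy-4H-chromen-4-one | CC(C)=CCC/C(C)=C/Cc1c(O)ccc2c1occc2=O
F9 | step 6 | rac-2-[4-(tert-butyldimethylsilyloxy)phenyl]-8-geranyl-7-(triisopropylsilyloxy)chroman-4-one | CC(C)=CCC/C(C)=C/Cc1c(O[Si](C(C)C)(C(C)C)C(C)C)ccc2c1OC(c1ccc(O[Si](C)(C)C(C)(C)C)cc1)CC2=O
F10 | step 6 | (2R,4R)-2-[4-(tert-butyldimethylsilyloxy)phenyl]-8-geranyl-7-(triisopropylsilyloxy)chroman-4-ol | CC(C)=CCC/C(C)=C/Cc1c(O[Si](C(C)C)(C(C)C)C(C)C)ccc2c1O[C@@H](c1ccc(O[Si](C)(C)C(C)(C)C)cc1)C[C@H]2O
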